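**Retrosynthetic overview**

1. Numbering: C1 carries the pendant aryl group, C2 the CH2OSO3H carbon (C9'), C3 the CH2OH carbon (C9), C4 is the ring CH2, and C4a/C8a fuse arene ring A to carbocyclic ring B. The route rests on one feature: the skeleton is two sinapyl (C6–C3) units joined only by C2–C3 and C1–C8a, and C9 and C9' stand 1,4 to each other, so one oxygen can bridge them.
2. End game: target ⇒ C9' alcohol 15 with C9–O capped ⇒ trans-fused γ-lactone 11 (C9' as C=O, C9 as OCH2). The unequal oxidation levels of C9' and C9 in the lactone allow the sulfate to be placed on C9' alone.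
3. Key disconnection: cutting C1–C8a and C2–C3 of 11 gives the open ester 9. In 9 the vinyl-arene C8a=C4a–C4=C3 (diene, ring A dearomatised in passing) is tied through C9–O–C9' to the E-cinnamate C1=C2 (dienophile).
4. Ring order: ring A and the pendant ring come from syringaldehyde. Ring B and the lactone ring form together in step 6, and the lactone ring is opened again in step 7. Ester 9 ⇒ alcohol 6 + acid 8, both from the one acrylate 5.

Key step: step 6

Remark 1: the catalyst is defined as the enantiomer that delivers the (1R,2S,3S) series. The sense of induction cannot be derived safely for an ester carbonyl that sits inside the tether, so it has to be checked on 11.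

Remark 2: the sulfate monoester is carried as its sodium salt and is turned into the free hydrogen sulfate of the target only in the last operation.

**Step 1**
Reactants: 1 syringaldehyde; 2 benzyl bromide
Product: 3 4-(benzyloxy)-3,5-dimethoxybenzaldehyde
Conditions: K2CO3, DMF, 60 °C
Reagents that add atoms: benzyl bromide (2), BrCc1ccccc1
Why: Williamson ether synthesis, in which the acidic phenol is deprotonated by K2CO3 and alkylated by the benzylic bromide while the aldehyde is inert.

**Step 2**
Reactants: 3 4-(benzyloxy)-3,5-dimethoxybenzaldehyde; 4 ethyl (triphenylphosphoranylidene)acetate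
Product: 5 ethyl (E)-3-[4-(benzyloxy)-3,5-dimethoxyphenyl]acrylate
Conditions: toluene, 90 °C
Reagents that add atoms: ethyl (triphenylphosphoranylidene)acetate (4), CCOC(=O)C=P(c1ccccc1)(c1ccccc1)c1ccccc1
Why: Wittig olefination with a stabilised ylide, which with aromatic aldehydes should give the E-acrylate needed for both halves of the precursor.

**Step 3**
Reactants: 5 ethyl (E)-3-[4-(benzyloxy)-3,5-dimethoxyphenyl]acrylate (one half of the material)
Product: 6 (E)-3-[4-(benzyloxy)-3,5-dimethoxyphenyl]prop-2-en-1-ol
Conditions: iBu2AlH (2.5 equiv), CH2Cl2, −78 → 0 °C; aq potassium sodium tartrate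
Reagents that add atoms: none
Why: 1,2-reduction of an α,β-unsaturated ester with iBu2AlH, which should stop at the allylic alcohol and leave the E-alkene and the benzyl ether untouched.

**Step 4**
Reactants: 5 ethyl (E)-3-[4-(benzyloxy)-3,5-dimethoxyphenyl]acrylate (other half of the material)
Product: 8 (E)-3-[4-(benzyloxy)-3,5-dimethoxyphenyl]acrylic acid, via lithium carboxylate 7 (not isolated)
Conditions: LiOH, THF–MeOH–H2O, 40 °C; then 1 M HCl
Reagents that add atoms: lithium hydroxide, [Li+].[OH-]
Why: Ester saponification followed by acidification, which does not affect the alkene geometry or the ether groups.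

**Step 5**
Reactants: 6 (E)-3-[4-(benzyloxy)-3,5-dimethoxyphenyl]prop-2-en-1-ol; 8 (E)-3-[4-(benzyloxy)-3,5-dimethoxyphenyl]acrylic acid
Product: 9 (E)-3-[4-(benzyloxy)-3,5-dimethoxyphenyl]allyl (E)-3-[4-(benzyloxy)-3,5-dimethoxyphenyl]acrylate
Conditions: DCC, DMAP (cat), CH2Cl2, 0 °C → rt
Reagents that add atoms: none
Why: Steglich esterification, whose neutral acyl-transfer conditions avoid ionisation of the electron-rich allylic alcohol and keep both alkenes E.

**Step 6**
Reactants: 9 (E)-3-[4-(benzyloxy)-3,5-dimethoxyphenyl]allyl (E)-3-[4-(benzyloxy)-3,5-dimethoxyphenyl]acrylate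
Product: 11 (3aS,9R,9aS)-7-(benzyloxy)-9-[4-(benzyloxy)-3,5-dimethoxyphenyl]-6,8-dimethoxy-3a,4,9,9a-tetrahydronaphtho[2,3-c]furan-1(3H)-one (route numbering 1R,2S,3S; 1,2-trans and 2,3-trans), via isotoluene cycloadduct 10 (not isolated)
Conditions: 3,3-diphenyl-1-(o-tolyl)tetrahydro-1H,3H-pyrrolo[1,2-c][1,3,2]oxazaborole (25 mol %, enantiomer chosen for the configuration of 11), (CF3SO2)2NH (20 mol %), CH2Cl2 (0.02 M), −40 °C → rt, Ar; enantiomeric purity to be raised by crystallisation of 11 if needed
Reagents that add atoms: none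
Why: Proposed new method: the cationic boron centre binds the tether carbonyl oxygen of 9, lowers the LUMO of C1=C2 and lets the vinyl-arene C8a=C4a–C4=C3 add suprafacially in a concerted, asynchronous [4+2] in which C1–C8a (activated β-carbon to an arene carbon ortho and para to OMe groups) runs ahead of C2–C3, after which isotoluene 10 rearomatises not by a concerted 1,3-shift, which is forbidden suprafacially, but by a proton relay through the acidic catalyst (protonation at C4, loss of H-8a). The closest known reaction types are the thermal intramolecular styrene Diels–Alder of cinnamyl cinnamates and arylpropiolates, which gives racemic aryltetralin and arylnaphthalene lactones, and the oxazaborolidinium-catalysed enantioselective Diels–Alder of acrylate, crotonate and fumarate esters with ordinary dienes, and neither covers a dearomatising diene under chiral catalysis. Ring B closes as the six-membered ring of the cycloaddition itself, and the γ-lactone closes in the same event as the five-membered ring C2–C9'–O–C9–C3 spanned by the three-atom tether, which forces the ester into its less populated E rotamer about C9'–O, a penalty that the carbonyl activation has to outweigh. C1 and C2 come out trans because the E-cinnamate adds suprafacially, C2 and C3 come out trans if the E-configured C3=C4 bond meets the dienophile with the tether carbonyl exo and the C1 aryl group endo over ring A, the transient C8a centre (H-8a cis to H-3) is erased on rearomatisation, and the absolute sense (addition to the Re faces of C1 and C2) rests on a catalyst phenyl group covering the other face of the bound cinnamate. The step needs periselectivity, secured because only the acid-side alkene is bound and polarised while only ring A serves as an unbound donor diene, it needs no regiocontrol on ring A because its two ortho carbons are equivalent, and it needs chemoselectivity against ionisation of the allylic C9–O bond, helped by the C7 benzyloxy group being twisted out of conjugation by its two OMe neighbours and by keeping the oxazaborolidine in slight excess over (CF3SO2)2NH so that no free strong acid is present.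

**Step 7**
Reactants: 11 trans-fused lactone
Product: 12 (1R,2S,3S)-7-(benzyloxy)-1-[4-(benzyloxy)-3,5-dimethoxyphenyl]-3-(hydroxymethyl)-N,6,8-trimethoxy-N-methyl-1,2,3,4-tetrahydronaphthalene-2-carboxamide
Conditions: MeNH(OMe)·HCl, AlMe3, CH2Cl2, 0 °C → rt; aq potassium sodium tartrate; crude product used at once
Reagents that add atoms: N,O-dimethylhydroxylamine hydrochloride, CNOC.Cl
Why: Weinreb-type aminolysis of a lactone with the aluminium amide made from AlMe3 and the amine salt, in which the strained trans-fused ring is opened at the C9' carbonyl, C9–OH is freed, C9' stays at the acid level and the weakly basic reagent leaves C2–H untouched.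

**Step 8**
Reactants: 12 hydroxy Weinreb amide
Product: 13 (1R,2S,3S)-7-(benzyloxy)-1-[4-(benzyloxy)-3,5-dimethoxyphenyl]-3-{[(benzyloxy)methoxy]methyl}-N,6,8-trimethoxy-N-methyl-1,2,3,4-tetrahydronaphthalene-2-carboxamide
Conditions: BnOCH2Cl, iPr2NEt, CH2Cl2, 0 °C → rt
Reagents that add atoms: benzyl chloromethyl ether, ClCOCc1ccccc1
Why: Alkoxymethyl ether formation under amine base, which generates no alkoxide so that attack of C9–O on the amide carbonyl (relactonisation) should stay slow, and which installs a group that falls in the final hydrogenolysis together with the aryl benzyl ethers.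

**Step 9**
Reactants: 13 benzyloxymethyl ether Weinreb amide
Product: 15 [(1R,2S,3S)-7-(benzyloxy)-1-[4-(benzyloxy)-3,5-dimethoxyphenyl]-3-{[(benzyloxy)methoxy]methyl}-6,8-dimethoxy-1,2,3,4-tetrahydronaphthalen-2-yl]methanol, via aldehyde 14 (not isolated)
Conditions: iBu2AlH (1.5 equiv), THF, −78 °C; MeOH, then NaBH4, −78 → 0 °C; aq potassium sodium tartrate
Reagents that add atoms: none
Why: Weinreb amide reduction, in which the chelated tetrahedral aluminium adduct collapses to aldehyde 14 only on the methanol quench and NaBH4 reduces it at once in the cold, so that the epimerisable C2 centre has no time to scramble.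

**Step 10**
Reactants: 15 C9' alcohol
Product: 17 sodium [(1R,2S,3S)-7-(benzyloxy)-1-[4-(benzyloxy)-3,5-dimethoxyphenyl]-3-{[(benzyloxy)methoxy]methyl}-6,8-dimethoxy-1,2,3,4-tetrahydronaphthalen-2-yl]methyl sulfate, via pyridinium sulfate 16 (not isolated)
Conditions: SO3·pyridine (5 equiv), pyridine, rt → 40 °C; aq NaHCO3; chromatography (CH2Cl2–MeOH)
Reagents that add atoms: sulfur trioxide–pyridine complex, O=S(=O)([O-])[n+]1ccccc1; sodium hydrogen carbonate, [Na+].OC([O-])=O
Why: O-sulfation of an alcohol with an amine–SO3 complex, where C9'–OH is the only free hydroxyl, the basic medium protects the acetal and the benzyl ethers, and NaHCO3 replaces the pyridinium ion that would slow the palladium catalyst of the last step.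

**Step 11**
Reactants: 17 protected sodium sulfate
Product: 19 [(1R,2S,3S)-7-hydroxy-1-(4-hydroxy-3,5-dimethoxyphenyl)-3-(hydroxymethyl)-6,8-dimethoxy-1,2,3,4-tetrahydronaphthalen-2-yl]methyl hydrogen sulfate (target), via sodium salt of the target 18 (not isolated)
Conditions: H2 (1 atm), 10% Pd/C, MeOH, rt; filter, concentrate; Dowex 50WX8 (H+ form), H2O, 0–5 °C; lyophilise
Reagents that add atoms: none
Why: Catalytic hydrogenolysis of benzylic C–O bonds removes both aryl benzyl ethers and the benzyl part of the acetal, whose hemiacetal loses formaldehyde, while the alkyl sulfate, the diarylmethine C1–H and the three stereocentres are inert, and cation exchange on a sulfonic acid resin in the cold then gives the free hydrogen sulfate.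

**Compound list**

1 | syringaldehyde (4-hydroxy-3,5-dimethoxybenzaldehyde) | COc1cc(C=O)cc(OC)c1O | starting material
2 | benzyl bromide | BrCc1ccccc1 | starting material
3 | 4-(benzyloxy)-3,5-dimethoxybenzaldehyde | COc1cc(C=O)cc(OC)c1OCc1ccccc1 | intermediate
4 | ethyl (triphenylphosphoranylidene)acetate | CCOC(=O)C=P(c1ccccc1)(c1ccccc1)c1ccccc1 | starting material
5 | ethyl (E)-3-[4-(benzyloxy)-3,5-dimethoxyphenyl]acrylate | CCOC(=O)/C=C/c1cc(OC)c(OCc2ccccc2)c(OC)c1 | intermediate
6 | (E)-3-[4-(benzyloxy)-3,5-dimethoxyphenyl]prop-2-en-1-ol | OC/C=C/c1cc(OC)c(OCc2ccccc2)c(OC)c1 | intermediate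
7 | lithium (E)-3-[4-(benzyloxy)-3,5-dimethoxyphenyl]acrylate (not isolated) | [Li+].[O-]C(=O)/C=C/c1cc(OC)c(OCc2ccccc2)c(OC)c1 | intermediate
8 | (E)-3-[4-(benzyloxy)-3,5-dimethoxyphenyl]acrylic acid | OC(=O)/C=C/c1cc(OC)c(OCc2ccccc2)c(OC)c1 | intermediate
9 | (E)-3-[4-(benzyloxy)-3,5-dimethoxyphenyl]allyl (E)-3-[4-(benzyloxy)-3,5-dimethoxyphenyl]acrylate (key-step precursor) | COc1cc(/C=C/COC(=O)/C=C/c2cc(OC)c(OCc3ccccc3)c(OC)c2)cc(OC)c1OCc1ccccc1 | intermediate
10 | isotoluene cycloadduct, route numbering (1R,2S,3S,8aS): as 11 but C8a is sp3 with H-8a cis to H-3, C4a=C4 is exocyclic to ring A, and C5=C6 and C7=C8 remain (not isolated) | COc1cc([C@@H]2[C@H]3C(=C[C@H](COC5=O)[C@H]25)C=C(OC)C(OCc4ccccc4)=C3OC)cc(OC)c1OCc1ccccc1 | intermediate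
11 | (3aS,9R,9aS)-7-(benzyloxy)-9-[4-(benzyloxy)-3,5-dimethoxyphenyl]-6,8-dimethoxy-3a,4,9,9a-tetrahydronaphtho[2,3-c]furan-1(3H)-one (key-step product) | COc1cc([C@@H]2c3c(cc(OC)c(OCc4ccccc4)c3OC)C[C@H](COC4=O)[C@H]24)cc(OC)c1OCc1ccccc1 | intermediate
12 | (1R,2S,3S)-hydroxy Weinreb amide (C9–OH free, C9' as CON(OMe)Me) | COc1cc([C@@H]2c3c(cc(OC)c(OCc4ccccc4)c3OC)C[C@H](CO)[C@H]2C(=O)N(C)OC)cc(OC)c1OCc1ccccc1 | intermediate
13 | (1R,2S,3S)-C9 benzyloxymethyl ether of 12 | COc1cc([C@@H]2c3c(cc(OC)c(OCc4ccccc4)c3OC)C[C@H](COCOCc4ccccc4)[C@H]2C(=O)N(C)OC)cc(OC)c1OCc1ccccc1 | intermediate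
14 | (1R,2S,3S)-C9' aldehyde (not isolated) | COc1cc([C@@H]2c3c(cc(OC)c(OCc4ccccc4)c3OC)C[C@H](COCOCc4ccccc4)[C@H]2C=O)cc(OC)c1OCc1ccccc1 | intermediate
15 | (1R,2S,3S)-C9' alcohol, C9 benzyloxymethyl ether, both phenols benzylated | COc1cc([C@@H]2c3c(cc(OC)c(OCc4ccccc4)c3OC)C[C@H](COCOCc4ccccc4)[C@H]2CO)cc(OC)c1OCc1ccccc1 | intermediate
16 | pyridinium salt of the C9' sulfate of 15 (not isolated) | COc1cc([C@@H]2c3c(cc(OC)c(OCc4ccccc4)c3OC)C[C@H](COCOCc4ccccc4)[C@H]2COS(=O)(=O)[O-])cc(OC)c1OCc1ccccc1.c1cc[nH+]cc1 | intermediate
17 | sodium salt of the C9' sulfate of 15 | COc1cc([C@@H]2c3c(cc(OC)c(OCc4ccccc4)c3OC)C[C@H](COCOCc4ccccc4)[C@H]2COS(=O)(=O)[O-])cc(OC)c1OCc1ccccc1.[Na+] | intermediate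
18 | sodium salt of the target (not isolated) | COc1cc([C@@H]2c3c(cc(OC)c(O)c3OC)C[C@H](CO)[C@H]2COS(=O)(=O)[O-])cc(OC)c1O.[Na+] | intermediate
19 | [(1R,2S,3S)-7-hydroxy-1-(4-hydroxy-3,5-dimethoxyphenyl)-3-(hydroxymethyl)-6,8-dimethoxy-1,2,3,4-tetrahydronaphthalen-2-yl]methyl hydrogen sulfate | COc1cc([C@@H]2c3c(cc(OC)c(O)c3OC)C[C@H](CO)[C@H]2COS(=O)(=O)O)cc(OC)c1O | target

**Step count**

- Total step count: 11.
- Longest linear sequence: 10 (steps 1, 2, 3, 5, 6, 7, 8, 9, 10, 11). Step 4 is a one-step branch from 5.

**Steps most likely to fail**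

**1. Step 6 (labelled step).**

What may go wrong:
- There may be no turnover, because an aryl-donor-substituted cinnamate is a weak dienophile for a diene that must give up aromaticity at temperatures the catalyst tolerates.
- The allylic C9–O bond may ionise, followed by cationic oligomerisation of the styrene.
- Exo/endo selectivity may be poor, which leaks material into the cis-fused series that cannot be corrected later.
- Facial selectivity may be poor.

Fallback, all known chemistry, sets out from 3 and comes back at 11:
- Stobbe condensation of 3 with dimethyl succinate (KOtBu, tBuOH) should give the (E)-arylidenesuccinic half-ester F1.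
- Asymmetric hydrogenation with [Rh(cod)(Et-DuPhos)]BF4 and H2 in MeOH should give the (S)-benzylsuccinic half-ester F2. The ligand antipode is chosen for the S acid, and the benzyl ether is inert to the homogeneous catalyst.
- Reduction of the ester group of its potassium carboxylate with Ca(BH4)2 (from CaCl2 and NaBH4, EtOH), then acidic work-up, should give the (S)-β-benzyl-γ-butyrolactone F3.
- Its lithium enolate (LiN(SiMe3)2, THF, −78 °C) should add to a second portion of 3 anti to the benzyl group to give the trans-α,β-disubstituted carbinol F4 as C1 epimers.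
- Short exposure to CF3CO2H in CH2Cl2 ionises the carbinol. C8a of ring A then captures the benzylic cation in a Friedel–Crafts alkylation that places the aryl group trans to C9' and gives 11.

**2. Step 7 (and the capping in step 8 that depends on it).**

What may go wrong:
- Opening of the carbonyl shielded by the C1 aryl group may be incomplete.
- The opening may reverse (relactonisation with loss of the amine) on work-up or before the C9 hydroxyl is capped.

Fallback sets out from 11 and comes back at 18. The two carbinol carbons are told apart by steric hindrance instead of by oxidation level: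
- LiAlH4 (THF, 0 °C) should reduce 11 to the di-O-benzyl diol F5.
- Trityl chloride (pyridine, DMAP, rt) should take the C9 hydroxyl, which is flanked by C4H2, in preference to the C9' hydroxyl next to the C1 aryl group. This gives the C9 trityl ether F6.
- SO3·pyridine should give the pyridinium sulfate F7, and NaHCO3 the sodium sulfate F8.
- H2 with 10% Pd/C in MeOH cleaves the two benzyl ethers and the trityl ether to give 18.

**3. Step 10 (its isolation problems are handed on to step 11).**

What may go wrong:
- Sulfation may be sluggish at the β-branched, crowded alcohol.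
- Acid traces in the SO3 complex may strip the acetal, with loss of site selectivity.
- The amphiphilic salt may be lost when it is separated from pyridine and inorganic sulfate.

Fallback sets out from 15 and comes back at 17. The sulfate is introduced in protected, neutral form:
- 1,2-Dimethyl-3-[(2,2,2-trichloroethoxy)sulfonyl]imidazolium triflate with 1,2-dimethylimidazole in CH2Cl2 should give the 2,2,2-trichloroethyl sulfate diester F9, which can be purified on silica.
- Zn and HCO2NH4 in MeOH at rt fragment the trichloroethyl group reductively to give the ammonium sulfate F10.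
- Evaporation with NaHCO3 exchanges the cation to give 17.

**Further compounds**

F1 | step 6 | (E)-4-[4-(benzyloxy)-3,5-dimethoxyphenyl]-3-(methoxycarbonyl)but-3-enoic acid | COC(=O)/C(CC(=O)O)=C/c1cc(OC)c(OCc2ccccc2)c(OC)c1
F2 | step 6 | (S)-3-[4-(benzyloxy)-3,5-dimethoxybenzyl]-4-methoxy-4-oxobutanoic acid | COc1cc(C[C@H](C(=O)OC)CC(=O)O)cc(OC)c1OCc1ccccc1
F3 | step 6 | (S)-4-[4-(benzyloxy)-3,5-dimethoxybenzyl]dihydrofuran-2(3H)-one | COc1cc(C[C@@H]2COC(=O)C2)cc(OC)c1OCc1ccccc1
F4 | step 6 | trans-3-{[4-(benzyloxy)-3,5-dimethoxyphenyl](hydroxy)methyl}-4-[4-(benzyloxy)-3,5-dimethoxybenzyl]dihydrofuran-2(3H)-one, carbinol epimers | COc1cc(C[C@@H]2COC(=O)[C@H]2C(O)c2cc(OC)c(OCc3ccccc3)c(OC)c2)cc(OC)c1OCc1ccccc1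
F5 | step 7 | (1R,2S,3S)-di-O-benzyl diol (C9–OH and C9'–OH free) | COc1cc([C@@H]2c3c(cc(OC)c(OCc4ccccc4)c3OC)C[C@H](CO)[C@H]2CO)cc(OC)c1OCc1ccccc1
F6 | step 7 | C9 trityl ether of F5 | COc1cc([C@@H]2c3c(cc(OC)c(OCc4ccccc4)c3OC)C[C@H](COC(c4ccccc4)(c4ccccc4)c4ccccc4)[C@H]2CO)cc(OC)c1OCc1ccccc1
F7 | step 7 | pyridinium salt of the C9' sulfate of F6 | COc1cc([C@@H]2c3c(cc(OC)c(OCc4ccccc4)c3OC)C[C@H](COC(c4ccccc4)(c4ccccc4)c4ccccc4)[C@H]2COS(=O)(=O)[O-])cc(OC)c1OCc1ccccc1.c1cc[nH+]cc1
F8 | step 7 | sodium salt of the C9' sulfate of F6 | COc1cc([C@@H]2c3c(cc(OC)c(OCc4ccccc4)c3OC)C[C@H](COC(c4ccccc4)(c4ccccc4)c4ccccc4)[C@H]2COS(=O)(=O)[O-])cc(OC)c1OCc1ccccc1.[Na+]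
F9 | step 10 | C9' 2,2,2-trichloroethyl sulfate diester of 15 | COc1cc([C@@H]2c3c(cc(OC)c(OCc4ccccc4)c3OC)C[C@H](COCOCc4ccccc4)[C@H]2COS(=O)(=O)OCC(Cl)(Cl)Cl)cc(OC)c1OCc1ccccc1
F10 | step 10 | ammonium salt of the C9' sulfate of 15 | COc1cc([C@@H]2c3c(cc(OC)c(OCc4ccccc4)c3OC)C[C@H](COCOCc4ccccc4)[C@H]2COS(=O)(=O)[O-])cc(OC)c1OCc1ccccc1.[NH4+]
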